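**Retrosynthetic overview**
- The strategy rests on the carbocycle C1–C6. Its cis oxygens on C2/C3, the C4=C5 alkene and the oxygen on C6 are the functionality of the quinic acid-derived 4,5-O-isopropylidene cyclohex-2-enone (carbonyl = C6, free α-methylene = C1). Only O1 and the C7–O arm are missing, and they sit on C1 as the two ends of a 1,2-diol.
- Disconnections, backwards: C3–OBz (selective acylation); oxirane C1–O–C6 (O1 displaces a C6 sulfonate with inversion); C6 carbinol (hydroxyl-directed reduction of the C6 ketone); C1–O and C7–O (osmylation of an exocyclic C1=C7 alkene anti to the cis-fused dioxolane); C1=C7 (Mannich methylenation of the enone); enone from (−)-quinic acid.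
- Ring order: the six-membered carbocycle comes intact from quinic acid. A dioxolane (acetonide, step 1) is a temporary control element, removed in step 12. The oxirane is the only ring of the target that is made, in step 13.

Key step: step 8

Remark: ring atoms carry the target numbering throughout (C1 quaternary oxirane carbon bearing C7, C2 CHOH, C3 CHOBz, C4=C5, C6 oxirane CH). β is the face of the C2 and C3 oxygens, α the opposite face. Compounds 9 and 10 are carried as C1 epimer mixtures because that centre becomes sp2 in step 7.

**Route**

Step 1
Reactants: 1 (−)-quinic acid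
Product: 2 3,4-O-isopropylidene-1,5-quinide (quinic acid numbering: acetonide on the cis 3,4-diol, lactone from the carboxyl to O5, tertiary 1-OH free)
Conditions: 2,2-dimethoxypropane, TsOH·H2O (cat.), acetone, reflux
Reagents that add atoms: 2,2-dimethoxypropane, COC(C)(C)OC
Why: Acid-catalysed transketalisation caps the only cis-vicinal diol while the carboxyl lactonises onto the syn 5-hydroxyl, so every stereocentre of quinic acid is carried over untouched.

Step 2
Reactants: 2 3,4-O-isopropylidene-1,5-quinide
Product: 3 acetonide triol (carboxyl reduced to CH2OH; free tertiary 1-OH, free 5-OH, 3,4-acetonide; configuration as in quinic acid)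
Conditions: NaBH4, EtOH, 0 °C to rt
Reagents that add atoms: none
Why: Hydride reduction of the strained, α-oxygenated lactone to the primary alcohol frees the 1,2-diol that is to be cleaved and leaves the acetal alone.

Step 3
Reactants: 3 acetonide triol
Product: 4 β-hydroxy ketone (3-hydroxy-4,5-(isopropylidenedioxy)cyclohexan-1-one; free hydroxyl trans to the neighbouring acetal oxygen)
Conditions: NaIO4, H2O (pH 7 phosphate buffer), 0 °C to rt
Reagents that add atoms: none
Why: Malaprade periodate cleavage of the tertiary/primary 1,2-diol removes the former carboxyl carbon as formaldehyde and leaves the ketone that becomes C6, the other vicinal oxygen pair being blocked by the acetal.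

Step 4
Reactants: 4 β-hydroxy ketone
Product: 6 (4S,5R)-4,5-(isopropylidenedioxy)cyclohex-2-en-1-one (target numbering: C6 ketone; C1H2; C2–O and C3–O both β in a cis-fused dioxolane; C4=C5), via β-mesyloxy ketone 5 (not isolated)
Conditions: MsCl, Et3N, CH2Cl2, 0 °C to rt
Reagents that add atoms: none
Why: Mesylation of the β-hydroxyl followed by E1cB elimination gives the conjugated enone, the sulfonate leaving far faster than the acetal oxygen on the other β-carbon, so C4=C5 is installed and C1 remains the only α'-methylene.

Step 5
Reactants: 6 acetonide enone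
Product: 7 cross-conjugated trimethylsilyl dienol ether (C6–OTMS, C1=C6 and C4=C5, acetonide unchanged)
Conditions: TMSOTf, Et3N, CH2Cl2, 0 °C; non-aqueous work-up, used crude
Reagents that add atoms: trimethylsilyl trifluoromethanesulfonate, C[Si](C)(C)OS(=O)(=O)C(F)(F)F
Why: Soft enolisation (silyl triflate and amine) at the only α'-methylene gives the 2-silyloxy-1,3-diene without forming a metal enolate that could expel the β-oxygen at C2.

Step 6
Reactants: 7 trimethylsilyl dienol ether; 8 dimethylmethyleneammonium iodide (Eschenmoser's salt)
Product: 9 Mannich base (C1-(dimethylaminomethyl) enone, C1 epimers)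
Conditions: CH2Cl2, 0 °C to rt; aq. NaHCO3 work-up, used crude
Reagents that add atoms: dimethylmethyleneammonium iodide, C=[N+](C)C.[I-]
Why: Mannich reaction of the silyl enol ether with the preformed iminium salt forms the C1–C7 bond at the enol carbon under non-basic conditions.

Step 7
Reactants: 9 Mannich base
Product: 11 (4S,5R)-4,5-(isopropylidenedioxy)-6-methylenecyclohex-2-en-1-one (exocyclic C1=C7; C6 ketone; C4=C5), via trimethylammonium iodide 10 (not isolated)
Conditions: MeI, CH2Cl2, rt; then sat. aq. NaHCO3, CH2Cl2, 0 °C to rt; cold solution of 11 used at once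
Reagents that add atoms: none
Why: N-Methylation and Hofmann-type E1cB loss of trimethylamine from the β-ammonio ketone give the α-methylene ketone under bicarbonate, the ammonium group being a far better leaving group than the C2 acetal oxygen.

Step 8
Reactants: 11 methylene dienone
Product: 12 diol (C1 tertiary hydroxyl α, C7H2OH β; C6 ketone, C4=C5 and C2/C3 acetonide unchanged)
Conditions: K2OsO2(OH)4 (1 mol%), NMO (1.1 equiv), citric acid (1 equiv), t-BuOH/H2O 1:1, 0 °C to rt
Reagents that add atoms: N-methylmorpholine N-oxide, C[N+]1([O-])CCOCC1; water, O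
Why: OsO4, formed from the osmate by NMO, adds to the exocyclic C1=C7 alkene by [3+2] cycloaddition to give a hexavalent osmium glycolate, which is hydrolysed while NMO returns the metal to the octavalent state; no ring is closed. The closest known reaction type is the Upjohn dihydroxylation of α-methylene ketones, run here in its citric acid variant for electron-poor alkenes, which also keeps the medium slightly acidic so that neither 11 nor the α-ketol product meets base. The new stereocentre C1 is controlled by the cis-fused dioxolane: its allylic C2–O bond and endo methyl group cover the β face, so osmium should add from the α face, anti to the allylic oxygen, placing the C1 hydroxyl α and C7 β. The step needs chemoselectivity for C1=C7 over the ring alkene C4=C5; the former is a terminal 1,1-disubstituted alkene, the latter a cis-disubstituted enone alkene flanked by the C3 acetal oxygen. A small excess of oxidant and stopping at consumption of 11 should keep the ring alkene intact.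

Step 9
Reactants: 12 diol; 13 benzoyl chloride
Product: 14 C7 benzoate (tertiary C1–OH α free, C6 ketone, acetonide)
Conditions: BzCl (1.05 equiv), pyridine, CH2Cl2, −20 to 0 °C
Reagents that add atoms: benzoyl chloride, O=C(Cl)c1ccccc1
Why: Esterification discriminates the primary C7 hydroxyl from the hindered tertiary α-ketol hydroxyl, and capping O7 removes the β-hydroxyl that could otherwise deliver hydride to the wrong face of C6.

Step 10
Reactants: 14 C7 benzoate
Product: 15 trans-C1,C6-diol (C6–OH β, C1–OH α, C7 benzoate, acetonide, C4=C5)
Conditions: Me4NBH(OAc)3, MeCN/AcOH 1:1, −30 to −20 °C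
Reagents that add atoms: none
Why: Saksena–Evans directed reduction: the α-oriented C1 hydroxyl exchanges onto boron and hands hydride to the α face of the C6 carbonyl, so the new hydroxyl is β and trans to O1, and the reagent without a directing hydroxyl is too weak to reduce the enone alkene or the benzoate.

Step 11
Reactants: 15 trans-C1,C6-diol
Product: 16 C6 methanesulfonate (OMs β; C1–OH α free; C7 benzoate; acetonide)
Conditions: MsCl (1.2 equiv), Et3N, CH2Cl2, −20 to 0 °C
Reagents that add atoms: methanesulfonyl chloride, CS(=O)(=O)Cl
Why: Sulfonylation takes place at the only secondary hydroxyl with retention at C6, the tertiary C1 hydroxyl being unreactive under these conditions.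

Step 12
Reactants: 16 C6 methanesulfonate
Product: 17 triol mesylate (C1–OH α, C2–OH and C3–OH β, C6–OMs β, C7 benzoate)
Conditions: AcOH/H2O 4:1, 40 °C
Reagents that add atoms: none
Why: Acid-catalysed acetal hydrolysis is done before the oxirane exists, so no acid-labile vinyl epoxide is exposed; the mesylate, whose ionisation is disfavoured by the flanking C–O bonds, and the benzoate should tolerate warm aqueous acetic acid.

Step 13
Reactants: 17 triol mesylate
Product: 18 epoxy diol (α-oxirane C1–O–C6, C2–OH and C3–OH β, C7 benzoate, C4=C5)
Conditions: DBU (1.5 equiv), CH2Cl2, 0 °C to rt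
Reagents that add atoms: none
Why: Intramolecular Williamson closure (3-exo-tet SN2): O1 on the α face attacks C6 anti to the β-mesylate, inverting C6 and giving the α-oxirane, and the weak non-nucleophilic amidine base should avoid benzoate cleavage, acyl shift to O2 and Payne rearrangement.

Step 14
Reactants: 18 epoxy diol; 13 benzoyl chloride
Product: 19 target, (1R,2S,3S,6S)-1-(benzoyloxymethyl)-2-hydroxy-7-oxabicyclo[4.1.0]hept-4-en-3-yl benzoate (locants as in the numbering used here)
Conditions: BzCl (1.05 equiv), pyridine, CH2Cl2, −40 to −20 °C
Reagents that add atoms: benzoyl chloride, O=C(Cl)c1ccccc1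
Why: Kinetic monoacylation should take the allylic, unhindered C3 hydroxyl, since the C2 hydroxyl is flanked by the quaternary C1 and lies cis to its benzoyloxymethyl arm; low temperature and one equivalent limit diacylation and acyl migration.

**Compound list**

1 | (−)-quinic acid, (1S,3R,4S,5R)-1,3,4,5-tetrahydroxycyclohexane-1-carboxylic acid | C1[C@H]([C@H]([C@@H](C[C@@]1(C(=O)O)O)O)O)O | starting material
2 | 3,4-O-isopropylidene-1,5-quinide | O[C@@]12C[C@H]3OC(C)(C)O[C@H]3[C@@H](C1)OC2=O | intermediate
3 | acetonide triol (1-hydroxymethyl, 1-OH, 5-OH free) | OC[C@]1(O)C[C@H]2OC(C)(C)O[C@H]2[C@H](O)C1 | intermediate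
4 | 3-hydroxy-4,5-(isopropylidenedioxy)cyclohexan-1-one | O=C1C[C@H]2OC(C)(C)O[C@H]2[C@H](O)C1 | intermediate
5 | β-mesyloxy ketone (mesylate of 4) | O=C1C[C@H]2OC(C)(C)O[C@H]2[C@H](OS(C)(=O)=O)C1 | intermediate (not isolated)
6 | (4S,5R)-4,5-(isopropylidenedioxy)cyclohex-2-en-1-one | O=C1C[C@H]2OC(C)(C)O[C@H]2C=C1 | intermediate
7 | cross-conjugated trimethylsilyl dienol ether of 6 | C[Si](C)(C)OC1=C[C@H]2OC(C)(C)O[C@H]2C=C1 | intermediate
8 | dimethylmethyleneammonium iodide (Eschenmoser's salt) | C=[N+](C)C.[I-] | starting material
9 | C1-(dimethylaminomethyl) enone (Mannich base, C1 epimers) | CN(C)CC1C(=O)C=C[C@@H]2OC(C)(C)O[C@H]12 | intermediate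
10 | C1-(trimethylammoniomethyl) enone iodide (C1 epimers) | C[N+](C)(C)CC1C(=O)C=C[C@@H]2OC(C)(C)O[C@H]12.[I-] | intermediate (not isolated)
11 | (4S,5R)-4,5-(isopropylidenedioxy)-6-methylenecyclohex-2-en-1-one | C=C1C(=O)C=C[C@@H]2OC(C)(C)O[C@H]12 | intermediate
12 | C1,C7-diol (C1–OH α, C7H2OH β) | OC[C@]1(O)C(=O)C=C[C@@H]2OC(C)(C)O[C@H]12 | intermediate
13 | benzoyl chloride | O=C(Cl)c1ccccc1 | starting material
14 | C7 benzoate of 12 | O=C(OC[C@]1(O)C(=O)C=C[C@@H]2OC(C)(C)O[C@H]12)c1ccccc1 | intermediate
15 | trans-C1,C6-diol (C6–OH β) | O=C(OC[C@]1(O)[C@H](O)C=C[C@@H]2OC(C)(C)O[C@H]12)c1ccccc1 | intermediate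
16 | C6 methanesulfonate of 15 | O=C(OC[C@]1(O)[C@H](OS(C)(=O)=O)C=C[C@@H]2OC(C)(C)O[C@H]12)c1ccccc1 | intermediate
17 | triol mesylate (acetonide removed) | O=C(OC[C@]1(O)[C@H](OS(C)(=O)=O)C=C[C@H](O)[C@@H]1O)c1ccccc1 | intermediate
18 | epoxy diol (α-oxirane, C7 benzoate) | O=C(OC[C@]12O[C@H]1C=C[C@H](O)[C@@H]2O)c1ccccc1 | intermediate
19 | (1R,2S,3S,6S)-1-(benzoyloxymethyl)-2-hydroxy-7-oxabicyclo[4.1.0]hept-4-en-3-yl benzoate | O=C(OC[C@]12O[C@H]1C=C[C@H](OC(=O)c1ccccc1)[C@@H]2O)c1ccccc1 | target

Total step count: 14
Longest linear sequence: 14 steps (1 to 19)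

**Steps most likely to fail**

Step 8. What may go wrong is competing osmylation of the ring alkene, loss of the labile dienone to dimerisation or aromatisation before it is oxidised, or incomplete face discrimination at C1. The fallback sets out from 7, avoids the dienone altogether and returns at 12. A Mukaiyama aldol reaction of 7 with aqueous formaldehyde under Yb(OTf)3 catalysis (THF/H2O, rt) should give the hydroxymethyl enone F1 as C1 epimers. TMSOTf/Et3N (CH2Cl2, 0 °C) silylates the alcohol and re-forms the dienol ether, giving the bis-silyl dienol ether F2. Rubottom oxidation with mCPBA (NaHCO3, CH2Cl2, −20 °C) should attack the electron-rich tetrasubstituted enol ether from the α face, anti to the dioxolane, and after silyl migration give the bis-silyl ether F3. Citric acid in aqueous methanol removes both silyl groups and gives 12.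

Step 10. What may go wrong is inefficient hydride delivery from the hindered tertiary hydroxyl, so that hydride arrives on the β face and the C6 epimer forms. The fallback sets out from 14 and returns at 15. A Luche reduction (NaBH4, CeCl3·7H2O, MeOH, −78 °C) is run under substrate control. If it gives 15 the problem is solved; if hydride again enters from the β face the product is the cis-diol F4. Mitsunobu esterification of F4 with chloroacetic acid (PPh3, DIAD, THF, 0 °C) inverts C6 and gives the chloroacetate F5. Thiourea with NaHCO3 in ethanol removes the chloroacetyl group without touching the benzoate and gives 15.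

Step 7. What may go wrong is fragmentation of the ammonium salt along the wrong path (loss of the C2 acetal oxygen followed by aromatisation) or base-induced polymerisation of the dienone as it forms. The fallback sets out from 7 and returns at 11 under neutral conditions. Lewis acid-mediated α-phenylthiomethylation of 7 with chloromethyl phenyl sulfide (ZnBr2 cat., CH2Cl2, rt) should give the sulfide F6. mCPBA (1 equiv, CH2Cl2, −78 °C) gives the sulfoxide F7. Warming in toluene (80 °C, CaCO3) brings about thermal syn-elimination of benzenesulfenic acid and delivers 11.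

**Further compounds**

F1 | step 8 | C1-(hydroxymethyl) enone (C1 epimers) | OCC1C(=O)C=C[C@@H]2OC(C)(C)O[C@H]12
F2 | step 8 | bis-trimethylsilyl dienol ether (C7–OTMS, C6–OTMS, C1=C6) | C[Si](C)(C)OCC1=C(O[Si](C)(C)C)C=C[C@@H]2OC(C)(C)O[C@H]12
F3 | step 8 | bis-trimethylsilyl ether of 12 | C[Si](C)(C)OC[C@]1(O[Si](C)(C)C)C(=O)C=C[C@@H]2OC(C)(C)O[C@H]12
F4 | step 10 | cis-C1,C6-diol (C6 epimer of 15, C6–OH α) | O=C(OC[C@]1(O)[C@@H](O)C=C[C@@H]2OC(C)(C)O[C@H]12)c1ccccc1
F5 | step 10 | C6 chloroacetate (C6–O β) | O=C(OC[C@]1(O)[C@H](OC(=O)CCl)C=C[C@@H]2OC(C)(C)O[C@H]12)c1ccccc1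
F6 | step 7 | C1-(phenylthiomethyl) enone (C1 epimers) | c1ccccc1SCC1C(=O)C=C[C@@H]2OC(C)(C)O[C@H]12
F7 | step 7 | C1-(phenylsulfinylmethyl) enone (epimers at C1 and sulfur) | O=S(CC1C(=O)C=C[C@@H]2OC(C)(C)O[C@H]12)c1ccccc1
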